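**Retrosynthetic overview**
1. The target is (−)-quinic acid carrying galloyl esters on O3, O4 and O5. It is reached by hydrogenolysis of a fully benzylated precursor, which comes from triple acylation of benzyl quinate.
2. Feature used: ring carbon C1 bears OH, CO2H and two CH2 groups (C2, C6), and C3 is a carbinol two bonds away whose oxygen is cis to O4. C1–C2 is therefore an aldol bond between a C1 α-keto ester and a C3 methyl ketone, and the only carbocycle (C1–C6) is closed there by a 6-(enolendo)-exo-trig intramolecular aldol of a 2,6-diketo ester.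
3. The C3 ketone of the resulting ketol is then reduced from the equatorial side (axial 3-OH, cis to O4 and to 1-OH).
4. The diketo ester comes from dimethyl D-tartrate: C4/C5 are held as a butane-2,3-diacetal, C6–C1 is made by alkylating a benzyl glyoxylate dithiane anion, and C3–C2 comes from the second ester via a Weinreb amide and MeMgBr.
5. Ring order: dioxane (protecting ring, step 1), then cyclohexane (step 9).

Key step: step 9

Remark: the target is 3,4,5-tri-O-galloyl-(−)-quinic acid, (1S,3R,4S,5R); quinic acid numbering is used for the ring and for its open-chain precursors, and the C1 ester is carried as benzyl from the start.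

**Step 1**
Reactants: 1 dimethyl D-tartrate
Product: 2 dimethyl (2S,3S,5S,6S)-5,6-dimethoxy-5,6-dimethyl-1,4-dioxane-2,3-dicarboxylate
Conditions: butane-2,3-dione, HC(OMe)3, camphorsulfonic acid (cat.), MeOH, reflux
Reagents that add atoms: butane-2,3-dione CC(=O)C(C)=O; methanol CO
Why: Acid-catalysed diacetal formation protects the trans-diol with both methoxy groups axial (anomeric effect) and both esters equatorial, and this six-membered diacetal is preferred to an acetonide because it is unstrained when trans-fused to the later cyclohexane and its ring C–O bonds resist β-elimination.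

**Step 2**
Reactants: 2 the diacetal diester
Product: 3 methyl (2S,3R,5S,6S)-3-(hydroxymethyl)-5,6-dimethoxy-5,6-dimethyl-1,4-dioxane-2-carboxylate
Conditions: NaBH4 (0.6 equiv), MeOH, −10 → 0 °C; recovered 2 recycled
Reagents that add atoms: none
Why: Borohydride reduction of an α-alkoxy ester, stopped at partial conversion, desymmetrises the C2-symmetric diester (the two esters are equivalent), and unreacted diester and over-reduced diol should be separable.

**Step 3**
Reactants: 3 the hydroxy ester
Product: 4 methyl (2S,3R,5S,6S)-5,6-dimethoxy-5,6-dimethyl-3-({[(trifluoromethyl)sulfonyl]oxy}methyl)-1,4-dioxane-2-carboxylate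
Conditions: Tf2O, 2,6-lutidine, CH2Cl2, −78 °C; cold aqueous work-up, used at once
Reagents that add atoms: triflic anhydride O=S(=O)(OS(=O)(=O)C(F)(F)F)C(F)(F)F
Why: O-Sulfonylation of the primary alcohol gives a triflate reactive enough for the hindered nucleophile of step 5, and it is kept cold so that the neighbouring ester carbonyl does not displace it.

**Step 4**
Reactants: 5 ethyl 1,3-dithiane-2-carboxylate
Product: 6 benzyl 1,3-dithiane-2-carboxylate
Conditions: BnOH (excess), Ti(OiPr)4 (cat.), toluene, 110 °C, EtOH distilled off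
Reagents that add atoms: benzyl alcohol OCc1ccccc1
Why: Titanate-catalysed transesterification driven by removal of ethanol installs the benzyl ester that the final hydrogenolysis will cleave together with the phenol ethers.

**Step 5**
Reactants: 6 benzyl 1,3-dithiane-2-carboxylate; 4 the triflate
Product: 8 benzyl 2-{[(2R,3S,5S,6S)-5,6-dimethoxy-3-(methoxycarbonyl)-5,6-dimethyl-1,4-dioxan-2-yl]methyl}-1,3-dithiane-2-carboxylate, via lithium ester enolate 7 (not isolated)
Conditions: LiN(SiMe3)2, THF, −78 °C; then 4, DMPU, −78 → −20 °C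
Reagents that add atoms: none
Why: SN2 alkylation of the ester-stabilised dithiane carbanion (Corey–Seebach umpolung, a glyoxylate anion equivalent) by a primary triflate forms the C6–C1 bond in the way 3-deoxy-2-ulosonates are assembled from sugar triflates, without touching C4 or C5.

**Step 6**
Reactants: 8 the dithiane diester
Product: 9 benzyl 2-({(2R,3S,5S,6S)-5,6-dimethoxy-3-[methoxy(methyl)carbamoyl]-5,6-dimethyl-1,4-dioxan-2-yl}methyl)-1,3-dithiane-2-carboxylate
Conditions: MeNH(OMe)·HCl, iPrMgCl, THF, −20 → 0 °C; aq. NH4Cl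
Reagents that add atoms: N,O-dimethylhydroxylamine hydrochloride CNOC.Cl
Why: Aminolysis by the magnesium amide converts the accessible α-alkoxy methyl ester into the Weinreb amide, whereas the benzyl ester on the quaternary dithiane carbon is too shielded to react and the equatorial C4 substituent has no drive to epimerise.

**Step 7**
Reactants: 9 the Weinreb amide
Product: 11 benzyl 2-{[(2R,3S,5S,6S)-3-acetyl-5,6-dimethoxy-5,6-dimethyl-1,4-dioxan-2-yl]methyl}-1,3-dithiane-2-carboxylate, via magnesium hemiaminal chelate 10 (not isolated)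
Conditions: MeMgBr, THF, −20 → 0 °C; aq. NH4Cl
Reagents that add atoms: methylmagnesium bromide C[Mg]Br
Why: Weinreb ketone synthesis, in which the chelated tetrahedral adduct 10 persists until work-up so that exactly one methyl group (the future C2) is added and the hindered benzyl ester is left alone.

**Step 8**
Reactants: 11 the methyl ketone dithiane
Product: 12 benzyl 3-[(2R,3S,5S,6S)-3-acetyl-5,6-dimethoxy-5,6-dimethyl-1,4-dioxan-2-yl]-2-oxopropanoate
Conditions: N-bromosuccinimide, 2,6-lutidine, acetone/H2O (9:1), −20 °C, a few minutes; aq. Na2S2O3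
Reagents that add atoms: water O
Why: Oxidative hydrolysis of the S,S-acetal (bromonium transfer to sulfur, then attack of water) frees the C1 ketone, the lutidine buffer protecting the diacetal and the short cold exposure sparing the enolisable methyl ketone.

**Step 9**
Reactants: 12 the 2,6-diketo ester
Product: 15 benzyl 4,5-O-[(2S,3S)-2,3-dimethoxybutane-2,3-diyl]-3-dehydroquinate, via pyrrolidine enamine 13 (not isolated), via cyclised iminium acetate 14 (not isolated)
Conditions: pyrrolidine (0.2 equiv), AcOH (0.2 equiv), CH2Cl2 (0.02 M), 0 °C; silica filtration, used at once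
Reagents that add atoms: none
Why: Pyrrolidine condenses with the C3 methyl ketone to give the less substituted enamine 13 (C2=C3), whose C2 adds to the C1 keto group of the α-keto ester while AcOH protonates the developing alkoxide, and iminium 14 is hydrolysed by the water released at the start, returning the amine. The closest known reaction is the enamine-mediated intramolecular aldol addition of the Hajos–Parrish type, here with an α-keto ester as acceptor, which is also the C1–C2 closure of dehydroquinate biosynthesis. The cyclohexane closes in the 6-(enolendo)-exo-trig mode through a chair trans-fused to the dioxane, whose own chair already holds C3 and C6 gauche and O4 and O5 equatorial. The new stereocentre C1 is controlled by this chair: the benzyl ester takes the equatorial position anti to C3 and the carbonyl oxygen the axial position gauche to the developing iminium carbon, where the forming alkoxide is stabilised by the acid and the positive nitrogen, so the C1–OH should come out axial and cis to O4 (natural 3-dehydroquinate configuration). The step needs regioselection for CH3 over C4–H, which the secondary amine secures because the alternative C3=C4 enamine would be tetrasubstituted and the C5–O5 ring bond of the rigid dioxane is poorly aligned for β-elimination from C4. It also needs addition without loss of O5 from the C6 enol of the keto ester (which otherwise can only lead to a four-membered ring and reverts) and without dehydration across C1–C2, which buffering, low temperature, high dilution and immediate reduction in step 10 are meant to secure.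

**Step 10**
Reactants: 15 the ketol
Product: 16 benzyl 4,5-O-[(2S,3S)-2,3-dimethoxybutane-2,3-diyl]quinate
Conditions: LiBH(s-Bu)3, THF, −78 °C; aq. NH4Cl
Reagents that add atoms: none
Why: Substrate-controlled hydride reduction in which the bulky trialkylborohydride cannot pass the axial C1–OH on the axial trajectory and attacks C3 from the equatorial side, which should set the new carbinol axial (cis to O4 and to 1-OH), while at −78 °C ketone reduction outruns deprotonation of the tertiary alcohol and hence retro-aldol opening.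

**Step 11**
Reactants: 16 the diacetal-protected benzyl quinate
Product: 17 benzyl (1S,3R,4S,5R)-1,3,4,5-tetrahydroxycyclohexane-1-carboxylate (benzyl quinate)
Conditions: CF3CO2H/H2O (9:1), 0 °C → rt
Reagents that add atoms: none
Why: Aqueous acid hydrolyses the bis-ketal to the trans-diol under conditions in which the benzyl ester and the tertiary carbinol are stable and lactonisation to the quinide is slow.

**Step 12**
Reactants: 18 3,4,5-tris(benzyloxy)benzoic acid
Product: 19 3,4,5-tris(benzyloxy)benzoyl chloride
Conditions: (COCl)2, DMF (cat.), CH2Cl2, 0 °C → rt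
Reagents that add atoms: oxalyl chloride ClC(=O)C(=O)Cl
Why: Acid chloride formation through the Vilsmeier-type chloroiminium salt activates the acid without affecting the benzyl ethers.

**Step 13**
Reactants: 17 benzyl quinate; 19 the acid chloride (three molecules are consumed for each molecule of benzyl quinate)
Product: 20 benzyl 3,4,5-tris-O-[3,4,5-tris(benzyloxy)benzoyl]quinate
Conditions: 19 (3.3 equiv in all), pyridine, DMAP (cat.), CH2Cl2, 0 °C → rt
Reagents that add atoms: 3,4,5-tris(benzyloxy)benzoyl chloride (the two further molecules) ClC(=O)c1cc(OCc2ccccc2)c(OCc2ccccc2)c(OCc2ccccc2)c1.ClC(=O)c1cc(OCc2ccccc2)c(OCc2ccccc2)c(OCc2ccccc2)c1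
Why: DMAP-catalysed acyl transfer from three molecules of the acid chloride esterifies the three secondary hydroxyls one after another (the equatorial O5 and O4 are expected to react before the axial O3), whereas the tertiary C1–OH, hindered and deactivated by the geminal ester, should stay free with only a small excess of 19.

**Step 14**
Reactants: 20 the perbenzylated triester
Product: 21 3,4,5-tri-O-galloylquinic acid (target)
Conditions: H2 (1 atm), 10% Pd/C, THF/EtOAc, rt
Reagents that add atoms: none
Why: Hydrogenolysis over Pd/C cleaves the nine benzyl ethers and the benzyl ester in one operation without touching the aryl esters or any stereocentre.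

**Compound list**
1 | dimethyl D-tartrate, dimethyl (2S,3S)-2,3-dihydroxybutanedioate | COC(=O)[C@@H](O)[C@H](O)C(=O)OC | starting material
2 | dimethyl (2S,3S,5S,6S)-5,6-dimethoxy-5,6-dimethyl-1,4-dioxane-2,3-dicarboxylate (esters equatorial, methoxy groups axial) | COC(=O)[C@H]1O[C@](C)(OC)[C@@](C)(OC)O[C@@H]1C(=O)OC | intermediate
3 | methyl (2S,3R,5S,6S)-3-(hydroxymethyl)-5,6-dimethoxy-5,6-dimethyl-1,4-dioxane-2-carboxylate | OC[C@H]1O[C@](C)(OC)[C@@](C)(OC)O[C@@H]1C(=O)OC | intermediate
4 | methyl (2S,3R,5S,6S)-5,6-dimethoxy-5,6-dimethyl-3-({[(trifluoromethyl)sulfonyl]oxy}methyl)-1,4-dioxane-2-carboxylate | O=S(=O)(OC[C@H]1O[C@](C)(OC)[C@@](C)(OC)O[C@@H]1C(=O)OC)C(F)(F)F | intermediate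
5 | ethyl 1,3-dithiane-2-carboxylate | CCOC(=O)C1SCCCS1 | starting material
6 | benzyl 1,3-dithiane-2-carboxylate | O=C(OCc1ccccc1)C1SCCCS1 | intermediate
7 | lithium enolate of 6 | [Li+].[O-]C(OCc1ccccc1)=C1SCCCS1 | intermediate
8 | benzyl 2-{[(2R,3S,5S,6S)-5,6-dimethoxy-3-(methoxycarbonyl)-5,6-dimethyl-1,4-dioxan-2-yl]methyl}-1,3-dithiane-2-carboxylate | O=C(OCc1ccccc1)C1(C[C@H]2O[C@](C)(OC)[C@@](C)(OC)O[C@@H]2C(=O)OC)SCCCS1 | intermediate
9 | benzyl 2-({(2R,3S,5S,6S)-5,6-dimethoxy-3-[methoxy(methyl)carbamoyl]-5,6-dimethyl-1,4-dioxan-2-yl}methyl)-1,3-dithiane-2-carboxylate | O=C(OCc1ccccc1)C1(C[C@H]2O[C@](C)(OC)[C@@](C)(OC)O[C@@H]2C(=O)N(C)OC)SCCCS1 | intermediate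
10 | bromomagnesium alkoxide of the tetrahedral adduct of 9 and MeMgBr (N,O-chelated; new carbon unassigned) | O=C(OCc1ccccc1)C1(C[C@H]2O[C@](C)(OC)[C@@](C)(OC)O[C@@H]2C(C)(O[Mg]Br)N(C)OC)SCCCS1 | intermediate
11 | benzyl 2-{[(2R,3S,5S,6S)-3-acetyl-5,6-dimethoxy-5,6-dimethyl-1,4-dioxan-2-yl]methyl}-1,3-dithiane-2-carboxylate | O=C(OCc1ccccc1)C1(C[C@H]2O[C@](C)(OC)[C@@](C)(OC)O[C@@H]2C(C)=O)SCCCS1 | intermediate
12 | benzyl 3-[(2R,3S,5S,6S)-3-acetyl-5,6-dimethoxy-5,6-dimethyl-1,4-dioxan-2-yl]-2-oxopropanoate (benzyl 3,7-dideoxy-4,5-O-[(2S,3S)-2,3-dimethoxybutane-2,3-diyl]-D-threo-hept-2,6-diulosonate) | O=C(OCc1ccccc1)C(=O)C[C@H]1O[C@](C)(OC)[C@@](C)(OC)O[C@@H]1C(C)=O | intermediate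
13 | pyrrolidine enamine of the methyl ketone of 12 (C2=C3) | O=C(OCc1ccccc1)C(=O)C[C@H]1O[C@](C)(OC)[C@@](C)(OC)O[C@@H]1C(=C)N1CCCC1 | intermediate
14 | pyrrolidinium-ylidene (iminium) acetate of ketol 15 (ring closed, C1–OH axial) | CC(=O)[O-].O=C(OCc1ccccc1)[C@@]1(O)C[C@H]2O[C@](C)(OC)[C@@](C)(OC)O[C@@H]2C(=[N+]2CCCC2)C1 | intermediate
15 | benzyl 4,5-O-[(2S,3S)-2,3-dimethoxybutane-2,3-diyl]-3-dehydroquinate (C3 ketone; C1–OH axial, cis to O4 and trans to O5; dioxane trans-fused at C4–C5) | O=C(OCc1ccccc1)[C@@]1(O)C[C@H]2O[C@](C)(OC)[C@@](C)(OC)O[C@@H]2C(=O)C1 | intermediate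
16 | benzyl 4,5-O-[(2S,3S)-2,3-dimethoxybutane-2,3-diyl]quinate (3-OH axial, cis to O4 and to 1-OH) | O=C(OCc1ccccc1)[C@@]1(O)C[C@H]2O[C@](C)(OC)[C@@](C)(OC)O[C@@H]2[C@H](O)C1 | intermediate
17 | benzyl (1S,3R,4S,5R)-1,3,4,5-tetrahydroxycyclohexane-1-carboxylate (benzyl quinate) | O=C(OCc1ccccc1)[C@@]1(O)C[C@@H](O)[C@H](O)[C@H](O)C1 | intermediate
18 | 3,4,5-tris(benzyloxy)benzoic acid | OC(=O)c1cc(OCc2ccccc2)c(OCc2ccccc2)c(OCc2ccccc2)c1 | starting material
19 | 3,4,5-tris(benzyloxy)benzoyl chloride | ClC(=O)c1cc(OCc2ccccc2)c(OCc2ccccc2)c(OCc2ccccc2)c1 | intermediate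
20 | benzyl 3,4,5-tris-O-[3,4,5-tris(benzyloxy)benzoyl]quinate | O=C(OCc1ccccc1)[C@@]1(O)C[C@@H](OC(=O)c2cc(OCc3ccccc3)c(OCc3ccccc3)c(OCc3ccccc3)c2)[C@H](OC(=O)c2cc(OCc3ccccc3)c(OCc3ccccc3)c(OCc3ccccc3)c2)[C@H](OC(=O)c2cc(OCc3ccccc3)c(OCc3ccccc3)c(OCc3ccccc3)c2)C1 | intermediate
21 | 3,4,5-tri-O-galloylquinic acid, (1S,3R,4S,5R)-1-hydroxy-3,4,5-tris[(3,4,5-trihydroxybenzoyl)oxy]cyclohexane-1-carboxylic acid | O=C(O[C@@H]1C[C@](O)(C(=O)O)C[C@@H](OC(=O)c2cc(O)c(O)c(O)c2)[C@H]1OC(=O)c1cc(O)c(O)c(O)c1)c1cc(O)c(O)c(O)c1 | target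

**Step count**
Total: 14 steps. Longest linear sequence: 12 steps (1–3, 5–11, 13, 14); steps 4 and 12 are side branches.

**Steps most likely to fail**

Step 9 (key aldol). The amine can also engage the more electrophilic C1 keto group, and enolisation toward C6 can expel O5 (β-elimination that opens the dioxane) or lead to intermolecular condensation. The ketol can lose its C1–OH through the product enamine and give the 3-dehydroshikimate ester, and facial discrimination at C1 may be incomplete. The fallback makes the C2 nucleophile by reduction instead of enolisation. It sets out from Weinreb amide 9, which with chloromethyllithium made in the flask (ICH2Cl, MeLi·LiBr, THF, −78 °C) should give the chloromethyl ketone F1. Unmasking as in step 8 gives the chloro diketo ester F2. SmI2 (2.2 equiv) in THF at −78 °C then cleaves the C–Cl bond to a samarium enolate that can only sit at C2 and closes onto C1 in a Reformatsky-type intramolecular aldol, with the trivalent samarium chelated between the enolate oxygen and the keto ester. Protonation comes back to the route at ketol 15.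

Step 10 (C3 reduction). Hydride may be delivered along the axial direction, giving the equatorial 3-epi alcohol, or the C1 alkoxide may trigger retro-aldol opening. The fallback inverts instead of selecting. It sets out from ketol 15, which NaBH4 in MeOH at −20 °C should reduce mainly by axial attack to the equatorial 3-epi alcohol F3. Mitsunobu esterification with acid 18 (PPh3, diisopropyl azodicarboxylate, toluene, 0 °C → rt) inverts C3 and installs the first galloyl unit as the axial ester, the 3-O-acylated diacetal F4; any natural epimer 16 formed alongside is taken to the same compound by direct acylation with 19. CF3CO2H/H2O then frees the 3-O-acylated 4,5-diol F5, and acylation of O4 and O5 with two molecules of 19 (pyridine, DMAP) comes back to the route at 20.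

Step 5 (alkylation). Substitution by the tertiary, stabilised carbanion at the β-oxygenated CH2 may be slow, and the triflate may decompose by elimination or by attack of the neighbouring ester carbonyl (lactone formation). The fallback reverses the polarity at C6 and needs no dithiane. It sets out from hydroxy ester 3: aminolysis as in step 6 gives the hydroxy Weinreb amide F6, MeMgBr gives the hydroxy methyl ketone F7, and Dess–Martin periodinane gives the keto aldehyde F8. Horner–Wadsworth–Emmons olefination of the aldehyde, chemoselective over the methyl ketone, with the lithium salt of benzyl 2-[(tert-butyldimethylsilyl)oxy]-2-(dimethoxyphosphoryl)acetate F9 (the benzyl analogue of the usual methyl ester reagent; LiN(SiMe3)2, THF, −78 °C) gives the silyl enol ether F10. HF·pyridine in THF at 0 °C removes the silyl group and the enol tautomerises, coming back to the route at diketo ester 12, so steps 6–8 are bypassed as well.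

**Further compounds**
F1 | step 9 | benzyl 2-{[(2R,3S,5S,6S)-3-(chloroacetyl)-5,6-dimethoxy-5,6-dimethyl-1,4-dioxan-2-yl]methyl}-1,3-dithiane-2-carboxylate | O=C(OCc1ccccc1)C1(C[C@H]2O[C@](C)(OC)[C@@](C)(OC)O[C@@H]2C(=O)CCl)SCCCS1
F2 | step 9 | benzyl 3-[(2R,3S,5S,6S)-3-(chloroacetyl)-5,6-dimethoxy-5,6-dimethyl-1,4-dioxan-2-yl]-2-oxopropanoate | O=C(OCc1ccccc1)C(=O)C[C@H]1O[C@](C)(OC)[C@@](C)(OC)O[C@@H]1C(=O)CCl
F3 | step 10 | benzyl 4,5-O-[(2S,3S)-2,3-dimethoxybutane-2,3-diyl]-3-epi-quinate (3-OH equatorial, trans to O4) | O=C(OCc1ccccc1)[C@@]1(O)C[C@H]2O[C@](C)(OC)[C@@](C)(OC)O[C@@H]2[C@@H](O)C1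
F4 | step 10 | benzyl 4,5-O-[(2S,3S)-2,3-dimethoxybutane-2,3-diyl]-3-O-[3,4,5-tris(benzyloxy)benzoyl]quinate | O=C(OCc1ccccc1)[C@@]1(O)C[C@H]2O[C@](C)(OC)[C@@](C)(OC)O[C@@H]2[C@H](OC(=O)c2cc(OCc3ccccc3)c(OCc3ccccc3)c(OCc3ccccc3)c2)C1
F5 | step 10 | benzyl 3-O-[3,4,5-tris(benzyloxy)benzoyl]quinate | O=C(OCc1ccccc1)[C@@]1(O)C[C@@H](O)[C@H](O)[C@H](OC(=O)c2cc(OCc3ccccc3)c(OCc3ccccc3)c(OCc3ccccc3)c2)C1
F6 | step 5 | (2S,3R,5S,6S)-3-(hydroxymethyl)-N,5,6-trimethoxy-N,5,6-trimethyl-1,4-dioxane-2-carboxamide | OC[C@H]1O[C@](C)(OC)[C@@](C)(OC)O[C@@H]1C(=O)N(C)OC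
F7 | step 5 | 1-[(2S,3R,5S,6S)-3-(hydroxymethyl)-5,6-dimethoxy-5,6-dimethyl-1,4-dioxan-2-yl]ethan-1-one | OC[C@H]1O[C@](C)(OC)[C@@](C)(OC)O[C@@H]1C(C)=O
F8 | step 5 | (2S,3S,5S,6S)-3-acetyl-5,6-dimethoxy-5,6-dimethyl-1,4-dioxane-2-carbaldehyde | O=C[C@H]1O[C@](C)(OC)[C@@](C)(OC)O[C@@H]1C(C)=O
F9 | step 5 | benzyl 2-[(tert-butyldimethylsilyl)oxy]-2-(dimethoxyphosphoryl)acetate | COP(=O)(OC)C(O[Si](C)(C)C(C)(C)C)C(=O)OCc1ccccc1
F10 | step 5 | benzyl 3-[(2R,3S,5S,6S)-3-acetyl-5,6-dimethoxy-5,6-dimethyl-1,4-dioxan-2-yl]-2-[(tert-butyldimethylsilyl)oxy]prop-2-enoate (alkene geometry not controlled) | O=C(OCc1ccccc1)C(O[Si](C)(C)C(C)(C)C)=C[C@H]1O[C@](C)(OC)[C@@](C)(OC)O[C@@H]1C(C)=O
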